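## Retrosynthetic overview

1. Target 20 comes from global desilylation of 19; the stilbene C=C of 19 is made by a Heck coupling of vinylarene 18 with aryl bromide 5 (18 from aldehyde 16 by Wittig methylenation).
2. Key step: both stereocentres of 16 are set at once by a catalytic asymmetric ionic (transfer) hydrogenation of the flat, achiral 2,3-diaryl-1,4-benzodioxine 14, run as a dynamic kinetic resolution of its C2-protonated oxocarbenium ion; anti hydride delivery gives the cis ring.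
3. 14 comes from cyclodehydration of keto phenol 12, which comes from 4-O-selective alkylation of 3,4-dihydroxybenzaldehyde 11 with α-bromodeoxybenzoin 10.
4. 10 comes from deoxybenzoin 6, made by Pd-catalysed α-arylation of acetophenone 3 with bromide 5 (5 is used twice).
5. Ring order: only the heterocycle is built (C–O alkylation in step 5, C–O hemiketalisation/dehydration in step 6, reduction to the dioxane in step 7); all benzene rings are bought.

Target stereochemistry as read from the SMILES: the two aryl groups are cis; the carbon bearing the 3,4-dihydroxyphenyl ring is R and the carbon bearing the 3,5-dihydroxyphenyl ring is S.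

Locants used throughout: O1, C2, C3, O4 in the heterocycle; C2 carries the 3,5-dioxygenated ring, C3 the 3,4-dioxygenated ring, C6 (para to O1) the formyl/vinyl/styryl group. TIPS = triisopropylsilyl; TIPSO = iPr3SiO.

Assumption: the (R)-configured acid catalyst in step 7 is taken to give the (2S,3R) product; the sense of induction has to be confirmed on the first run, and the (S)-catalyst is used instead if it is opposite, with no other change.

## Route

Step 1
Reactants: 1 1-(3,4-dihydroxyphenyl)ethanone; 2 chlorotriisopropylsilane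
Product: 3 1-[3,4-bis(TIPSO)phenyl]ethanone
Conditions: iPr3SiCl (2.4 equiv), imidazole (5 equiv), DMF, 25 to 45 °C
Reagents that add atoms: chlorotriisopropylsilane (2), CC(C)[Si](Cl)(C(C)C)C(C)C
Why: Imidazole-promoted O-silylation of both phenols; TIPS ethers survive the later base, acid and Pd steps and come off at the end with buffered fluoride, which spares the stilbene and the cis-benzodioxane.

Step 2
Reactants: 4 5-bromobenzene-1,3-diol; 2 chlorotriisopropylsilane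
Product: 5 1-bromo-3,5-bis(TIPSO)benzene
Conditions: iPr3SiCl (2.3 equiv), imidazole (5 equiv), DMF, 25 °C
Reagents that add atoms: chlorotriisopropylsilane (2), CC(C)[Si](Cl)(C(C)C)C(C)C
Why: Same O-silylation; the product serves both as the α-arylation partner (step 3) and as the Heck partner (step 9).

Step 3
Reactants: 3 1-[3,4-bis(TIPSO)phenyl]ethanone (1.2 equiv); 5 1-bromo-3,5-bis(TIPSO)benzene
Product: 6 1-[3,4-bis(TIPSO)phenyl]-2-[3,5-bis(TIPSO)phenyl]ethanone
Conditions: Pd(OAc)2 (2 mol%), 2-dicyclohexylphosphino-2'-methylbiphenyl (4 mol%), K3PO4 (2.3 equiv), toluene, 80 °C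
Reagents that add atoms: none
Why: Buchwald–Hartwig-type ketone α-arylation (oxidative addition of Ar–Br to zerovalent palladium, enolate transmetalation, C–C reductive elimination); the bulky biarylphosphine favours mono-arylation and K3PO4 is mild enough for aryl silyl ethers.

Step 4
Reactants: 6 deoxybenzoin; 7 trimethylsilyl trifluoromethanesulfonate; 8 N-bromosuccinimide
Product: 10 2-bromo-1-[3,4-bis(TIPSO)phenyl]-2-[3,5-bis(TIPSO)phenyl]ethanone (racemic), via trimethylsilyl enol ether 9 (not isolated)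
Conditions: Me3SiOTf (1.3 equiv), Et3N (1.6 equiv), CH2Cl2, 0 °C; solvent swap; then NBS (1.05 equiv), THF, −78 to 0 °C
Reagents that add atoms: N-bromosuccinimide (8), O=C1CCC(=O)N1Br (gives Br); trimethylsilyl trifluoromethanesulfonate (7), C[Si](C)(C)OS(=O)(=O)C(F)(F)F (Me3Si is carried only by intermediate 9)
Why: Soft enolisation then electrophilic α-bromination of the silyl enol ether, which directs Br+ to the α-carbon and not to the electron-rich silyloxyarenes; the new stereocentre is racemic and is erased in step 6.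

Step 5
Reactants: 10 α-bromoketone; 11 3,4-dihydroxybenzaldehyde (1.2 equiv)
Product: 12 4-{2-[3,4-bis(TIPSO)phenyl]-1-[3,5-bis(TIPSO)phenyl]-2-oxoethoxy}-3-hydroxybenzaldehyde (racemic)
Conditions: KHCO3 (1.2 equiv), DMF, 25 to 40 °C
Reagents that add atoms: none
Why: Williamson-type SN2 etherification; the 4-OH para to the formyl group is much the more acidic, so bicarbonate generates only that phenoxide, which displaces the activated α-keto benzylic bromide and places the para oxygen on the carbon bearing the 3,5-ring.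

Step 6
Reactants: 12 keto phenol
Product: 14 3-[3,4-bis(TIPSO)phenyl]-2-[3,5-bis(TIPSO)phenyl]-1,4-benzodioxine-6-carbaldehyde, via cyclic hemiketal 13 (not isolated)
Conditions: p-TsOH·H2O (10 mol%), toluene, reflux, Dean–Stark
Reagents that add atoms: none
Why: Acid-catalysed hemiketalisation by the free 3-OH followed by dehydration (the classical catechol/benzoin route to 2,3-diaryl-1,4-benzodioxines) gives the fully conjugated enediol diether and removes the racemic stereocentre.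

Step 7
Reactants: 14 benzodioxine aldehyde
Product: 16 (2S,3R)-3-[3,4-bis(TIPSO)phenyl]-2-[3,5-bis(TIPSO)phenyl]-2,3-dihydro-1,4-benzodioxine-6-carbaldehyde (cis), via benzodioxinium cation 15 (not isolated)
Conditions: (R)-3,3'-bis(2,4,6-triisopropylphenyl)-1,1'-binaphthyl-2,2'-diyl N-(trifluoromethanesulfonyl)phosphoramide (5 mol%), diethyl 2,6-dimethyl-1,4-dihydropyridine-3,5-dicarboxylate (Hantzsch ester, 1.5 equiv), 5 Å MS, toluene, 0 to 25 °C
Reagents that add atoms: none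
Why: Proposed new method: the chiral acid protonates C2 reversibly, because only that places the cation at C3 where O4 and the para-silyloxyphenyl ring stabilise it (O1 is deactivated by the para-formyl group), so the two C2-epimeric oxocarbenium/phosphoramidate ion pairs interconvert through 14; the Hantzsch ester then delivers hydride to C3 anti to the pseudo-axial C2 aryl (A1,2 strain), which sets cis, while the chiral counter-anion chooses which ion pair is reduced, which sets (2S,3R) in a dynamic kinetic resolution. Closest known reaction types are the chiral phosphoric acid/Hantzsch ester transfer hydrogenation of 2,3-disubstituted quinolines (same enamine to C3-protonated iminium resolution, cis products), ion-pairing reductions of benzopyrylium ions, and the cis-selective hydride reduction of 3-substituted flavylium ions.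

Step 8
Reactants: 16 cis-aldehyde; 17 methyltriphenylphosphonium bromide
Product: 18 (2S,3R)-3-[3,4-bis(TIPSO)phenyl]-2-[3,5-bis(TIPSO)phenyl]-6-ethenyl-2,3-dihydro-1,4-benzodioxine
Conditions: Ph3PCH3Br (1.5 equiv), NaN(SiMe3)2 (1.4 equiv), THF, 0 °C; then 16, 0 to 25 °C
Reagents that add atoms: methyltriphenylphosphonium bromide (17), C[P+](c1ccccc1)(c1ccccc1)c1ccccc1.[Br-]
Why: Wittig methylenation of a non-enolisable aryl aldehyde with a preformed, salt-free ylide; the ring C–H bonds are not acidic enough to epimerise and no free phenol is present to open the ring.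

Step 9
Reactants: 18 vinylarene; 5 1-bromo-3,5-bis(TIPSO)benzene (1.2 equiv)
Product: 19 (2S,3R)-3-[3,4-bis(TIPSO)phenyl]-2-[3,5-bis(TIPSO)phenyl]-6-{(E)-2-[3,5-bis(TIPSO)phenyl]ethenyl}-2,3-dihydro-1,4-benzodioxine
Conditions: Pd2(dba)3 (1.5 mol%), [HP(t-Bu)3]BF4 (6 mol%), Cy2NMe (1.3 equiv), 1,4-dioxane, 70 °C
Reagents that add atoms: none
Why: Mizoroki–Heck reaction at zerovalent palladium; syn-carbopalladation at the terminal carbon and syn-β-hydride elimination give the (E)-stilbene, and the mild amine base leaves the stereocentres and silyl ethers alone.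

Step 10
Reactants: 19 hexa-TIPS ether
Product: 20 (2S,3R)-3-(3,4-dihydroxyphenyl)-2-(3,5-dihydroxyphenyl)-6-[(E)-2-(3,5-dihydroxyphenyl)ethenyl]-2,3-dihydro-1,4-benzodioxine (target)
Conditions: Bu4NF (7 equiv), AcOH (8 equiv), THF, 0 to 25 °C, degassed; reversed-phase purification
Reagents that add atoms: none
Why: Fluoride-driven cleavage of all six aryl silyl ethers; the acetic acid buffer keeps the phenols protonated, so the para-hydroxybenzyl aryl ether cannot open to a quinone methide (no cis-to-trans leakage), and the stilbene is untouched.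

## Compound list

1 | 1-(3,4-dihydroxyphenyl)ethanone | CC(=O)c1ccc(O)c(O)c1 | starting material
2 | chlorotriisopropylsilane | CC(C)[Si](Cl)(C(C)C)C(C)C | starting material
3 | 1-[3,4-bis(TIPSO)phenyl]ethanone | CC(=O)c1ccc(O[Si](C(C)C)(C(C)C)C(C)C)c(O[Si](C(C)C)(C(C)C)C(C)C)c1 | intermediate
4 | 5-bromobenzene-1,3-diol | Oc1cc(O)cc(Br)c1 | starting material
5 | 1-bromo-3,5-bis(TIPSO)benzene | Brc1cc(O[Si](C(C)C)(C(C)C)C(C)C)cc(O[Si](C(C)C)(C(C)C)C(C)C)c1 | intermediate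
6 | 1-[3,4-bis(TIPSO)phenyl]-2-[3,5-bis(TIPSO)phenyl]ethanone | O=C(Cc1cc(O[Si](C(C)C)(C(C)C)C(C)C)cc(O[Si](C(C)C)(C(C)C)C(C)C)c1)c1ccc(O[Si](C(C)C)(C(C)C)C(C)C)c(O[Si](C(C)C)(C(C)C)C(C)C)c1 | intermediate
7 | trimethylsilyl trifluoromethanesulfonate | C[Si](C)(C)OS(=O)(=O)C(F)(F)F | starting material
8 | N-bromosuccinimide | O=C1CCC(=O)N1Br | starting material
9 | (Z)-1-[3,4-bis(TIPSO)phenyl]-2-[3,5-bis(TIPSO)phenyl]-1-(trimethylsilyloxy)ethene | C[Si](C)(C)O/C(=C\c1cc(O[Si](C(C)C)(C(C)C)C(C)C)cc(O[Si](C(C)C)(C(C)C)C(C)C)c1)c1ccc(O[Si](C(C)C)(C(C)C)C(C)C)c(O[Si](C(C)C)(C(C)C)C(C)C)c1 | intermediate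
10 | 2-bromo-1-[3,4-bis(TIPSO)phenyl]-2-[3,5-bis(TIPSO)phenyl]ethanone (racemic) | O=C(C(Br)c1cc(O[Si](C(C)C)(C(C)C)C(C)C)cc(O[Si](C(C)C)(C(C)C)C(C)C)c1)c1ccc(O[Si](C(C)C)(C(C)C)C(C)C)c(O[Si](C(C)C)(C(C)C)C(C)C)c1 | intermediate
11 | 3,4-dihydroxybenzaldehyde | O=Cc1ccc(O)c(O)c1 | starting material
12 | 4-{2-[3,4-bis(TIPSO)phenyl]-1-[3,5-bis(TIPSO)phenyl]-2-oxoethoxy}-3-hydroxybenzaldehyde (racemic) | O=Cc1ccc(OC(C(=O)c2ccc(O[Si](C(C)C)(C(C)C)C(C)C)c(O[Si](C(C)C)(C(C)C)C(C)C)c2)c2cc(O[Si](C(C)C)(C(C)C)C(C)C)cc(O[Si](C(C)C)(C(C)C)C(C)C)c2)c(O)c1 | intermediate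
13 | 3-[3,4-bis(TIPSO)phenyl]-2-[3,5-bis(TIPSO)phenyl]-3-hydroxy-2,3-dihydro-1,4-benzodioxine-6-carbaldehyde (racemic, diastereomer mixture) | O=Cc1ccc2c(c1)OC(O)(c3ccc(O[Si](C(C)C)(C(C)C)C(C)C)c(O[Si](C(C)C)(C(C)C)C(C)C)c3)C(c3cc(O[Si](C(C)C)(C(C)C)C(C)C)cc(O[Si](C(C)C)(C(C)C)C(C)C)c3)O2 | intermediate
14 | 3-[3,4-bis(TIPSO)phenyl]-2-[3,5-bis(TIPSO)phenyl]-1,4-benzodioxine-6-carbaldehyde | O=Cc1ccc2c(c1)OC(c3ccc(O[Si](C(C)C)(C(C)C)C(C)C)c(O[Si](C(C)C)(C(C)C)C(C)C)c3)=C(c3cc(O[Si](C(C)C)(C(C)C)C(C)C)cc(O[Si](C(C)C)(C(C)C)C(C)C)c3)O2 | intermediate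
15 | (2S)-3-[3,4-bis(TIPSO)phenyl]-2-[3,5-bis(TIPSO)phenyl]-6-formyl-2H-1,4-benzodioxin-4-ium (ion pair with the chiral phosphoramidate; the reduced epimer is shown) | O=Cc1ccc2c(c1)[O+]=C(c3ccc(O[Si](C(C)C)(C(C)C)C(C)C)c(O[Si](C(C)C)(C(C)C)C(C)C)c3)[C@H](c3cc(O[Si](C(C)C)(C(C)C)C(C)C)cc(O[Si](C(C)C)(C(C)C)C(C)C)c3)O2 | intermediate
16 | (2S,3R)-3-[3,4-bis(TIPSO)phenyl]-2-[3,5-bis(TIPSO)phenyl]-2,3-dihydro-1,4-benzodioxine-6-carbaldehyde (cis) | O=Cc1ccc2c(c1)O[C@H](c3ccc(O[Si](C(C)C)(C(C)C)C(C)C)c(O[Si](C(C)C)(C(C)C)C(C)C)c3)[C@H](c3cc(O[Si](C(C)C)(C(C)C)C(C)C)cc(O[Si](C(C)C)(C(C)C)C(C)C)c3)O2 | intermediate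
17 | methyltriphenylphosphonium bromide | C[P+](c1ccccc1)(c1ccccc1)c1ccccc1.[Br-] | starting material
18 | (2S,3R)-3-[3,4-bis(TIPSO)phenyl]-2-[3,5-bis(TIPSO)phenyl]-6-ethenyl-2,3-dihydro-1,4-benzodioxine | C=Cc1ccc2c(c1)O[C@H](c3ccc(O[Si](C(C)C)(C(C)C)C(C)C)c(O[Si](C(C)C)(C(C)C)C(C)C)c3)[C@H](c3cc(O[Si](C(C)C)(C(C)C)C(C)C)cc(O[Si](C(C)C)(C(C)C)C(C)C)c3)O2 | intermediate
19 | (2S,3R)-3-[3,4-bis(TIPSO)phenyl]-2-[3,5-bis(TIPSO)phenyl]-6-{(E)-2-[3,5-bis(TIPSO)phenyl]ethenyl}-2,3-dihydro-1,4-benzodioxine | CC(C)[Si](C(C)C)(C(C)C)Oc1cc(O[Si](C(C)C)(C(C)C)C(C)C)cc(/C=C/c2ccc3c(c2)O[C@H](c4ccc(O[Si](C(C)C)(C(C)C)C(C)C)c(O[Si](C(C)C)(C(C)C)C(C)C)c4)[C@H](c4cc(O[Si](C(C)C)(C(C)C)C(C)C)cc(O[Si](C(C)C)(C(C)C)C(C)C)c4)O3)c1 | intermediate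
20 | (2S,3R)-3-(3,4-dihydroxyphenyl)-2-(3,5-dihydroxyphenyl)-6-[(E)-2-(3,5-dihydroxyphenyl)ethenyl]-2,3-dihydro-1,4-benzodioxine (CNP0283264.2) | Oc1cc(O)cc(/C=C/c2ccc3c(c2)O[C@H](c2ccc(O)c(O)c2)[C@H](c2cc(O)cc(O)c2)O3)c1 | target

## Step count and risks

Total step count: 10. Longest linear sequence: 9 steps (steps 1, 3, 4, 5, 6, 7, 8, 9, 10; step 2 is the side branch).

Most likely to fail, step 7. The asymmetric ionic hydrogenation is new. It may give low ee, leak trans isomer, or ionise the product at the para-silyloxybenzylic C3–O bond. The fallback sets out from 6 and comes back at 16, replacing catalyst control by a stereospecific inversion/retention sequence. Ketone 6 is reduced with NaBH4 to the racemic 1-[3,4-bis(TIPSO)phenyl]-2-[3,5-bis(TIPSO)phenyl]ethanol F1 and dehydrated (cat. p-TsOH·H2O, toluene, 80 °C) to the (E)-stilbene F2. Asymmetric epoxidation with 1,2:4,5-di-O-isopropylidene-L-erythro-2,3-hexodiulo-2,6-pyranose (the enantiomer of the fructose-derived Shi ketone) and KHSO5 gives the (2S,3S)-trans-epoxide F3. The phenoxide of commercial 4-fluoro-3-hydroxybenzaldehyde (O=Cc1ccc(F)c(O)c1; K3PO4, DMF, 50 °C) opens F3 by SN2 with inversion at the para-oxygenated benzylic carbon to give the erythro fluoro alcohol 3-{(1R,2S)-1-[3,4-bis(TIPSO)phenyl]-2-[3,5-bis(TIPSO)phenyl]-2-hydroxyethoxy}-4-fluorobenzaldehyde F4. KN(SiMe3)2 in THF at 0 °C then closes the ring by intramolecular SNAr para to the formyl group, with retention at the carbinol, giving 16; one inversion plus one retention from a trans-epoxide makes the ring cis.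

Second, step 5. The SN2 site is a hindered, enolisable secondary α-bromoketone, and 3-O-alkylation, halophilic reduction or silyl transfer can compete. The fallback sets out from 3 and comes back at 14; it also bypasses steps 3 and 4 and brings in the 3,5-ring by cross-coupling instead. Ketone 3 is brominated (Me3SiOTf/Et3N, then NBS) to 2-bromo-1-[3,4-bis(TIPSO)phenyl]ethanone F5. This unhindered primary bromide alkylates 11 at the 4-OH (KHCO3, DMF) to give keto phenol 4-{2-[3,4-bis(TIPSO)phenyl]-2-oxoethoxy}-3-hydroxybenzaldehyde F6, which is cyclodehydrated (cat. p-TsOH·H2O, toluene, reflux) to 3-[3,4-bis(TIPSO)phenyl]-1,4-benzodioxine-6-carbaldehyde F7. NBS, then Et3N (CH2Cl2, 0 °C), brominates the nucleophilic enol-ether carbon C2 to give 2-bromo-3-[3,4-bis(TIPSO)phenyl]-1,4-benzodioxine-6-carbaldehyde F8. Separately, 5 is borylated (bis(pinacolato)diboron, PdCl2(dppf), KOAc, dioxane, 80 °C) to 2-[3,5-bis(TIPSO)phenyl]-4,4,5,5-tetramethyl-1,3,2-dioxaborolane F9. Suzuki–Miyaura coupling of F8 with F9 (Pd(OAc)2, 2-dicyclohexylphosphino-2',6'-dimethoxybiphenyl, K3PO4, toluene/water, 60 °C) gives 14.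

Third, step 9. The Heck coupling on an electron-rich styrene can give the branched 1,1-diaryl isomer or stall with the hindered bromide, and it heats the cis-benzodioxane with palladium hydrides present. The fallback sets out from 18 (with 5) and comes back at 19, forming the stilbene by metathesis instead. Bromide 5 is vinylated (potassium vinyltrifluoroborate, PdCl2(dppf), Et3N, i-PrOH, 80 °C) to 1-ethenyl-3,5-bis(TIPSO)benzene F10. Cross-metathesis of 18 with excess F10 (RuCl2(1,3-dimesitylimidazolidin-2-ylidene)(=CH-C6H4-2-O-i-Pr), the second-generation Hoveyda–Grubbs catalyst, 5 mol%, CH2Cl2, 40 °C) gives the (E)-stilbene 19; the homodimer of F10 is separated by chromatography.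

## Further compounds

F1 | step 7 | 1-[3,4-bis(TIPSO)phenyl]-2-[3,5-bis(TIPSO)phenyl]ethanol (racemic) | OC(Cc1cc(O[Si](C(C)C)(C(C)C)C(C)C)cc(O[Si](C(C)C)(C(C)C)C(C)C)c1)c1ccc(O[Si](C(C)C)(C(C)C)C(C)C)c(O[Si](C(C)C)(C(C)C)C(C)C)c1
F2 | step 7 | (E)-1-[3,4-bis(TIPSO)phenyl]-2-[3,5-bis(TIPSO)phenyl]ethene | CC(C)[Si](C(C)C)(C(C)C)Oc1cc(O[Si](C(C)C)(C(C)C)C(C)C)cc(/C=C/c2ccc(O[Si](C(C)C)(C(C)C)C(C)C)c(O[Si](C(C)C)(C(C)C)C(C)C)c2)c1
F3 | step 7 | (2S,3S)-2-[3,4-bis(TIPSO)phenyl]-3-[3,5-bis(TIPSO)phenyl]oxirane | O1[C@@H](c2ccc(O[Si](C(C)C)(C(C)C)C(C)C)c(O[Si](C(C)C)(C(C)C)C(C)C)c2)[C@@H]1c3cc(O[Si](C(C)C)(C(C)C)C(C)C)cc(O[Si](C(C)C)(C(C)C)C(C)C)c3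
F4 | step 7 | 3-{(1R,2S)-1-[3,4-bis(TIPSO)phenyl]-2-[3,5-bis(TIPSO)phenyl]-2-hydroxyethoxy}-4-fluorobenzaldehyde | O=Cc1ccc(F)c(c1)O[C@H](c3ccc(O[Si](C(C)C)(C(C)C)C(C)C)c(O[Si](C(C)C)(C(C)C)C(C)C)c3)[C@H](c3cc(O[Si](C(C)C)(C(C)C)C(C)C)cc(O[Si](C(C)C)(C(C)C)C(C)C)c3)O
F5 | step 5 | 2-bromo-1-[3,4-bis(TIPSO)phenyl]ethanone | O=C(CBr)c1ccc(O[Si](C(C)C)(C(C)C)C(C)C)c(O[Si](C(C)C)(C(C)C)C(C)C)c1
F6 | step 5 | 4-{2-[3,4-bis(TIPSO)phenyl]-2-oxoethoxy}-3-hydroxybenzaldehyde | O=Cc1ccc(OCC(=O)c2ccc(O[Si](C(C)C)(C(C)C)C(C)C)c(O[Si](C(C)C)(C(C)C)C(C)C)c2)c(O)c1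
F7 | step 5 | 3-[3,4-bis(TIPSO)phenyl]-1,4-benzodioxine-6-carbaldehyde | O=Cc1ccc2c(c1)OC(c3ccc(O[Si](C(C)C)(C(C)C)C(C)C)c(O[Si](C(C)C)(C(C)C)C(C)C)c3)=CO2
F8 | step 5 | 2-bromo-3-[3,4-bis(TIPSO)phenyl]-1,4-benzodioxine-6-carbaldehyde | O=Cc1ccc2c(c1)OC(c3ccc(O[Si](C(C)C)(C(C)C)C(C)C)c(O[Si](C(C)C)(C(C)C)C(C)C)c3)=C(Br)O2
F9 | step 5 | 2-[3,5-bis(TIPSO)phenyl]-4,4,5,5-tetramethyl-1,3,2-dioxaborolane | CC1(C)OB(OC1(C)C)c1cc(O[Si](C(C)C)(C(C)C)C(C)C)cc(O[Si](C(C)C)(C(C)C)C(C)C)c1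
F10 | step 9 | 1-ethenyl-3,5-bis(TIPSO)benzene | C=Cc1cc(O[Si](C(C)C)(C(C)C)C(C)C)cc(O[Si](C(C)C)(C(C)C)C(C)C)c1
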